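**Retrosynthetic overview**
1. Target 15 ⇐ penta-MOM ether 14 by global acid methanolysis; the 4'-OMe is the only O-alkyl group that stays.
2. 14 ⇐ ynone 8 + 6-iodoflavone 13 by one new palladium-catalysed arylative cyclisation that makes the C3–C6'' biaryl bond and the pyranone ring of the acacetin half together.
3. 8 ⇐ phloroglucinol (tris-MOM ether, ortho-lithiation/formylation) + 4-ethynylanisole (acetylide addition, oxidation).
4. 13 ⇐ apigenin by 7,4'-di-O-MOM protection, 5-OH-directed C6 iodination and 5-O-MOM capping.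
5. Ring order: the apigenin chromone is bought in; the pyranone ring of the acacetin half is closed last, in the coupling step.

Assumption: the SMILES carries no stereodescriptor and the molecule has no stereocentre; the C3–C6'' axis is unspecified, so no axial control is attempted (any atropisomers form as the racemate).

**Step 1**
Reactants: 1 phloroglucinol
Product: 2 1,3,5-tris(methoxymethoxy)benzene
Conditions: MOMCl (3.6 equiv), i-Pr2NEt (4 equiv), DMF, 0 °C → rt
Reagents that add atoms: chloromethyl methyl ether (MOMCl), COCCl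
Why: Williamson-type O-alkylation (acetal protection), in which the hard electrophile MOMCl alkylates all three phenolic oxygens under amine base.

**Step 2**
Reactants: 2 1,3,5-tris(methoxymethoxy)benzene
Product: 4 2,4,6-tris(methoxymethoxy)benzaldehyde, via aryllithium 3 (not isolated)
Conditions: n-BuLi, TMEDA, THF, 0 °C; DMF, 0 °C → rt; H2O
Reagents that add atoms: N,N-dimethylformamide, CN(C)C=O (formyl carbon and oxygen of 4); n-butyllithium, [Li]CCCC (lithium of 3)
Why: Directed ortho-metalation between two OMOM groups (all three ring positions are equivalent) followed by formylation of the aryllithium with DMF.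

**Step 3**
Reactants: 5 4-ethynylanisole; 4 2,4,6-tris(methoxymethoxy)benzaldehyde
Product: 7 rac-3-(4-methoxyphenyl)-1-[2,4,6-tris(methoxymethoxy)phenyl]prop-2-yn-1-ol, via lithium acetylide 6 (not isolated)
Conditions: 5, n-BuLi, THF, −78 °C; then 4, −78 → 0 °C; H2O; used crude
Reagents that add atoms: n-butyllithium, [Li]CCCC (supplies the lithium of 6; no non-hydrogen atom of 7)
Why: 1,2-addition of a lithium acetylide to an aldehyde; the carbinol stereocentre forms as the racemate, which does not matter because step 4 oxidises it away.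

**Step 4**
Reactants: 7 rac-3-(4-methoxyphenyl)-1-[2,4,6-tris(methoxymethoxy)phenyl]prop-2-yn-1-ol
Product: 8 3-(4-methoxyphenyl)-1-[2,4,6-tris(methoxymethoxy)phenyl]prop-2-yn-1-one
Conditions: MnO2 (excess), CH2Cl2, rt
Reagents that add atoms: none
Why: MnO2 oxidation of a benzylic-propargylic alcohol under neutral conditions that leave the MOM ethers and the alkyne untouched.

**Step 5**
Reactants: 9 apigenin
Product: 10 5-hydroxy-7-(methoxymethoxy)-2-[4-(methoxymethoxy)phenyl]-4H-chromen-4-one
Conditions: MOMCl (2.3 equiv), K2CO3, DMF, 0 °C → rt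
Reagents that add atoms: chloromethyl methyl ether (MOMCl), COCCl
Why: Selective Williamson O-alkylation of the 7- and 4'-phenols, the 5-OH staying free because it is hydrogen-bonded to the C4 carbonyl.

**Step 6**
Reactants: 10 5-hydroxy-7-(methoxymethoxy)-2-[4-(methoxymethoxy)phenyl]-4H-chromen-4-one
Product: 11 5-hydroxy-6-iodo-7-(methoxymethoxy)-2-[4-(methoxymethoxy)phenyl]-4H-chromen-4-one
Conditions: BnMe3N·ICl2 (1.1 equiv), CaCO3, CH2Cl2/MeOH, rt
Reagents that add atoms: benzyltrimethylammonium dichloroiodate, C[N+](C)(C)Cc1ccccc1.Cl[I-]Cl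
Why: Electrophilic aromatic iodination in which the free chelated 5-OH directs the electrophile ortho to itself, to C6 (5-O-alkylated flavones go to C8), while CaCO3 buffers the HCl so the MOM ethers survive.

**Step 7**
Reactants: 11 5-hydroxy-6-iodo-7-(methoxymethoxy)-2-[4-(methoxymethoxy)phenyl]-4H-chromen-4-one
Product: 13 6-iodo-5,7-bis(methoxymethoxy)-2-[4-(methoxymethoxy)phenyl]-4H-chromen-4-one, via sodium phenoxide 12 (not isolated)
Conditions: NaH, DMF, 0 °C; then MOMCl, 0 °C → rt
Reagents that add atoms: sodium hydride, [Na+].[H-] (sodium of 12); chloromethyl methyl ether (MOMCl), COCCl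
Why: Williamson O-alkylation of the sodium phenoxide (NaH breaks the hydrogen bond of the hindered 5-OH), which caps the oxygen so the o-iodophenol cannot undergo Larock-type benzofuran annulation in step 8.

**Step 8**
Reactants: 8 3-(4-methoxyphenyl)-1-[2,4,6-tris(methoxymethoxy)phenyl]prop-2-yn-1-one (1.3 equiv); 13 6-iodo-5,7-bis(methoxymethoxy)-2-[4-(methoxymethoxy)phenyl]-4H-chromen-4-one
Product: 14 3-{5,7-bis(methoxymethoxy)-2-[4-(methoxymethoxy)phenyl]-4-oxo-4H-chromen-6-yl}-5,7-bis(methoxymethoxy)-2-(4-methoxyphenyl)-4H-chromen-4-one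
Conditions: Pd2(dba)3 (2.5 mol %), SPhos (10 mol %), AgOPiv (1.5 equiv), 4 Å MS, PhMe, 80 °C
Reagents that add atoms: none
Why: Proposed new method: a dealkoxymethylative arylative oxypalladation, in which oxidative addition of zerovalent palladium/SPhos into the hindered carbon–iodine bond of 13 and iodide abstraction by AgOPiv give a cationic aryl complex of divalent palladium that π-activates the ynone, the ortho MOM-ether oxygen attacks the anisyl-bearing alkyne carbon anti to palladium (6-endo-dig, favoured by the ynone polarisation and the p-anisyl group), pivalate removes the methoxymethyl group from the resulting oxonium as methoxymethyl pivalate, and C–C reductive elimination from the (chromon-3-yl)(aryl)palladium forms the C3–C6'' bond, so the pyranone ring and the biaryl bond arise in one step with no stereocentre created; the MOM ether acts as a latent phenoxide that cannot cyclise before the aryl group is on palladium (a free phenol would give the 3-H flavone), the two ortho OMOM groups of 8 are equivalent so only one regioisomer is possible, and the di-ortho-substituted aryl group disfavours competing syn-carbopalladation; the closest known reaction types are the Cacchi aminopalladation/reductive-elimination annulation of o-alkynylanilines and o-alkynylphenols with aryl halides, the ICl-induced cyclisation of o-alkoxyaryl ynones to 3-iodochromones and the platinum-catalysed carboalkoxylation of o-alkynylphenyl acetals.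

**Step 9**
Reactants: 14 3-{5,7-bis(methoxymethoxy)-2-[4-(methoxymethoxy)phenyl]-4-oxo-4H-chromen-6-yl}-5,7-bis(methoxymethoxy)-2-(4-methoxyphenyl)-4H-chromen-4-one
Product: 15 5,7-dihydroxy-3-[5,7-dihydroxy-2-(4-hydroxyphenyl)-4-oxo-4H-chromen-6-yl]-2-(4-methoxyphenyl)-4H-chromen-4-one
Conditions: HCl (2 M in MeOH), MeOH/THF, 50 °C
Reagents that add atoms: none
Why: Acid-catalysed acetal methanolysis (transacetalisation to dimethoxymethane) removes all five MOM groups while the aryl methyl ether is inert under these mild conditions, and no stereocentre is present to scramble.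

**Compound list**
1 | phloroglucinol (benzene-1,3,5-triol) | Oc1cc(O)cc(O)c1 | starting material
2 | 1,3,5-tris(methoxymethoxy)benzene | COCOc1cc(OCOC)cc(OCOC)c1 | intermediate
3 | [2,4,6-tris(methoxymethoxy)phenyl]lithium | [Li]c1c(OCOC)cc(OCOC)cc1OCOC | intermediate (not isolated)
4 | 2,4,6-tris(methoxymethoxy)benzaldehyde | O=Cc1c(OCOC)cc(OCOC)cc1OCOC | intermediate
5 | 4-ethynylanisole (1-ethynyl-4-methoxybenzene) | C#Cc1ccc(OC)cc1 | starting material
6 | lithium (4-methoxyphenyl)acetylide | [Li]C#Cc1ccc(OC)cc1 | intermediate (not isolated)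
7 | rac-3-(4-methoxyphenyl)-1-[2,4,6-tris(methoxymethoxy)phenyl]prop-2-yn-1-ol (racemic at C1) | COc1ccc(C#CC(O)c2c(OCOC)cc(OCOC)cc2OCOC)cc1 | intermediate
8 | 3-(4-methoxyphenyl)-1-[2,4,6-tris(methoxymethoxy)phenyl]prop-2-yn-1-one | COc1ccc(C#CC(=O)c2c(OCOC)cc(OCOC)cc2OCOC)cc1 | intermediate
9 | apigenin (5,7-dihydroxy-2-(4-hydroxyphenyl)-4H-chromen-4-one) | O=c1cc(-c2ccc(O)cc2)oc2cc(O)cc(O)c12 | starting material
10 | 5-hydroxy-7-(methoxymethoxy)-2-[4-(methoxymethoxy)phenyl]-4H-chromen-4-one | COCOc1ccc(-c2cc(=O)c3c(O)cc(OCOC)cc3o2)cc1 | intermediate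
11 | 5-hydroxy-6-iodo-7-(methoxymethoxy)-2-[4-(methoxymethoxy)phenyl]-4H-chromen-4-one | COCOc1ccc(-c2cc(=O)c3c(O)c(I)c(OCOC)cc3o2)cc1 | intermediate
12 | sodium 6-iodo-7-(methoxymethoxy)-2-[4-(methoxymethoxy)phenyl]-4-oxo-4H-chromen-5-olate | COCOc1ccc(-c2cc(=O)c3c([O-])c(I)c(OCOC)cc3o2)cc1.[Na+] | intermediate (not isolated)
13 | 6-iodo-5,7-bis(methoxymethoxy)-2-[4-(methoxymethoxy)phenyl]-4H-chromen-4-one | COCOc1ccc(-c2cc(=O)c3c(OCOC)c(I)c(OCOC)cc3o2)cc1 | intermediate
14 | 3-{5,7-bis(methoxymethoxy)-2-[4-(methoxymethoxy)phenyl]-4-oxo-4H-chromen-6-yl}-5,7-bis(methoxymethoxy)-2-(4-methoxyphenyl)-4H-chromen-4-one | COc1ccc(-c2oc3cc(OCOC)cc(OCOC)c3c(=O)c2-c2c(OCOC)cc3oc(-c4ccc(OCOC)cc4)cc(=O)c3c2OCOC)cc1 | intermediate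
15 | 5,7-dihydroxy-3-[5,7-dihydroxy-2-(4-hydroxyphenyl)-4-oxo-4H-chromen-6-yl]-2-(4-methoxyphenyl)-4H-chromen-4-one (CNP0273516.0) | COc1ccc(-c2oc3cc(O)cc(O)c3c(=O)c2-c2c(O)cc3oc(-c4ccc(O)cc4)cc(=O)c3c2O)cc1 | target

**Step count and risks**
Total step count: 9. Longest linear sequence: 6 steps (steps 1, 2, 3, 4, 8, 9, from phloroglucinol 1 to target 15).

Three steps most likely to fail:

Step 3 (the carbinol 7 carries a 2,4,6-trialkoxyphenyl group and ionises very easily, so it may decompose on handling). The fallback works at the ketone oxidation level and skips both 4 and 7. It sets out from 5 and from 2 and comes back at 8. Lithium acetylide 6, made from 5 as in step 3, is acylated with N-methoxy-N-methylcarbamoyl chloride in THF at −78 °C to give N-methoxy-3-(4-methoxyphenyl)-N-methylprop-2-ynamide F1. Aryllithium 3, made from 2 as in step 2, is then added to F1 at −78 °C and the chelated adduct is quenched cold with water, which gives ynone 8 directly (Weinreb ketone synthesis).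

Step 7 (alkylation of a chelated phenol flanked by iodine may stall, or the MOM ether may be too crowded). The fallback swaps the acetal for an ester, since acylation is far less sensitive to this hindrance. It sets out from 11 and comes back at 15. Compound 11 is acetylated (Ac2O, DMAP, pyridine, rt) to give 6-iodo-7-(methoxymethoxy)-2-[4-(methoxymethoxy)phenyl]-4-oxo-4H-chromen-5-yl acetate F2. F2 is coupled with 8 under the step 8 conditions to give 6-[5,7-bis(methoxymethoxy)-2-(4-methoxyphenyl)-4-oxo-4H-chromen-3-yl]-7-(methoxymethoxy)-2-[4-(methoxymethoxy)phenyl]-4-oxo-4H-chromen-5-yl acetate F3. The HCl/MeOH treatment of step 9 then removes the acetate (as methyl acetate) together with the four MOM groups and delivers 15.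

Step 8 (the proposed new method; the risks are hydroarylation or carbopalladation of the ynone, protodeiodination of 13, and a slow attack by the acetal oxygen). The fallback uses known chemistry only and separates ring closure from biaryl formation. It sets out from 8 and 13 and comes back at 14. Ynone 8 undergoes electrophilic iodocyclisation with ICl in CH2Cl2 at −78 °C (the oxonium loses its MOM group as MOMCl) to give 3-iodo-5,7-bis(methoxymethoxy)-2-(4-methoxyphenyl)-4H-chromen-4-one F4. Iodide 13 undergoes Miyaura borylation (B2pin2, Pd(dppf)Cl2, KOAc, dioxane, 90 °C) to give 5,7-bis(methoxymethoxy)-2-[4-(methoxymethoxy)phenyl]-6-(4,4,5,5-tetramethyl-1,3,2-dioxaborolan-2-yl)-4H-chromen-4-one F5. Suzuki–Miyaura coupling of F4 with F5 (Pd(OAc)2, SPhos, K3PO4, PhMe/H2O, 100 °C), as used for isoflavones from 3-iodochromones, gives 14.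

**Further compounds**
F1 | step 3 | N-methoxy-3-(4-methoxyphenyl)-N-methylprop-2-ynamide | COc1ccc(C#CC(=O)N(C)OC)cc1
F2 | step 7 | 6-iodo-7-(methoxymethoxy)-2-[4-(methoxymethoxy)phenyl]-4-oxo-4H-chromen-5-yl acetate | COCOc1ccc(-c2cc(=O)c3c(OC(C)=O)c(I)c(OCOC)cc3o2)cc1
F3 | step 7 | 6-[5,7-bis(methoxymethoxy)-2-(4-methoxyphenyl)-4-oxo-4H-chromen-3-yl]-7-(methoxymethoxy)-2-[4-(methoxymethoxy)phenyl]-4-oxo-4H-chromen-5-yl acetate | COc1ccc(-c2oc3cc(OCOC)cc(OCOC)c3c(=O)c2-c2c(OCOC)cc3oc(-c4ccc(OCOC)cc4)cc(=O)c3c2OC(C)=O)cc1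
F4 | step 8 | 3-iodo-5,7-bis(methoxymethoxy)-2-(4-methoxyphenyl)-4H-chromen-4-one | COc1ccc(-c2oc3cc(OCOC)cc(OCOC)c3c(=O)c2I)cc1
F5 | step 8 | 5,7-bis(methoxymethoxy)-2-[4-(methoxymethoxy)phenyl]-6-(4,4,5,5-tetramethyl-1,3,2-dioxaborolan-2-yl)-4H-chromen-4-one | COCOc1ccc(-c2cc(=O)c3c(OCOC)c(B4OC(C)(C)C(C)(C)O4)c(OCOC)cc3o2)cc1
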